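The route rests on the C6–C7 bond (ring-B methylene to aryl ketone; abietane numbering). It exploits the fact that C6 and the acid carbon C3 are joined through C5–C10–C1–C2. A temporary C3–C6 bond therefore folds side chain and C5/C6 into a cyclohexenone ring that carries the ring-C benzoate on quaternary C10. In one operation an isopropenyl cuprate adds to C5 of this enone anti to the aryl group. The regiodefined C6 enolate then acylates the ortho ester carbon C7, closing ring B as a benzobicyclo[3.3.1]nonanedione. The expelled methoxide cleaves C3–C6 by retro-Claisen and releases the propanoate. The enone comes from an enantioselective quinone Diels–Alder reaction.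

Key step: step 10

Remark on numbering: abietane numbers are used for atoms throughout. C10 is the quaternary carbon, C5 the methine bearing isopropenyl, C6 the methylene and C7 the ketone. C8, C9 and C11–C14 form ring C, C1–C2–C3 is the propanoic acid chain, and "ring T" is the temporary ring C10–C1–C2–C3–C6–C5.
The pybox–Gd(OTf)3 complex is defined as the enantiomer that gives the (R) configuration at C10 of 11. The sense of induction is to be established on the first run.

Step 1
Reactants: 1 1,2,4-trimethoxybenzene
Product: 3 2-(2,3,6-trimethoxyphenyl)propan-2-ol, via aryllithium 2 (not isolated)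
Conditions: n-BuLi, THF, 0 °C → rt; acetone, −78 °C → rt; H2O
Reagents that add atoms: acetone CC(C)=O
Why: Directed ortho-metalation takes place at the C–H flanked by two methoxy groups (future C13) and the aryllithium adds 1,2 to acetone; no stereocenter is formed.

Step 2
Reactants: 3 2-(2,3,6-trimethoxyphenyl)propan-2-ol
Product: 4 1,2,4-trimethoxy-3-(propan-2-yl)benzene
Conditions: Et3SiH, CF3CO2H, CH2Cl2, 0 °C → rt
Reagents that add atoms: none
Why: Ionic hydrogenation, in which the tertiary benzylic cation stabilised by two ortho methoxy groups takes hydride from Et3SiH while the aryl methyl ethers stay inert.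

Step 3
Reactants: 4 1,2,4-trimethoxy-3-(propan-2-yl)benzene
Product: 5 2,4,5-trimethoxy-3-(propan-2-yl)benzaldehyde
Conditions: POCl3, DMF, 0 → 70 °C; ice–H2O
Reagents that add atoms: N,N-dimethylformamide CN(C)C=O; water O
Why: Vilsmeier–Haack formylation goes to the only position that is ortho to one methoxy group and para to another (future C8), which places C7 on the ring.

Step 4
Reactants: 5 2,4,5-trimethoxy-3-(propan-2-yl)benzaldehyde
Product: 6 methyl 2,4,5-trimethoxy-3-(propan-2-yl)benzoate
Conditions: I2, KOH, MeOH, 0 °C
Reagents that add atoms: methanol CO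
Why: Oxidative esterification, in which the hemiacetal formed with methanol is oxidised by the iodine/base couple, so no separate acid stage is needed and ring and ethers are untouched.

Step 5
Reactants: 6 methyl 2,4,5-trimethoxy-3-(propan-2-yl)benzoate
Product: 7 methyl 4-methoxy-3,6-dioxo-5-(propan-2-yl)cyclohexa-1,4-diene-1-carboxylate
Conditions: (NH4)2Ce(NO3)6, MeCN–H2O, 0 °C; used directly
Reagents that add atoms: water O
Why: Oxidative demethylation of the para-dimethoxy pair gives the p-quinone, and the remaining C12 methoxy group stays as a vinylogous ester that tempers the reactive acylquinone.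

Step 6
Reactants: 8 4-methylanisole
Product: 9 1-methoxy-4-methylcyclohexa-1,4-diene
Conditions: Li, NH3 (l), t-BuOH, THF, −78 → −33 °C; H2O
Reagents that add atoms: none
Why: Birch reduction of an anisole gives the 2,5-dihydro isomer with both donor substituents on the remaining double bonds.

Step 7
Reactants: 9 1-methoxy-4-methylcyclohexa-1,4-diene
Product: 10 1-methoxy-4-methylcyclohexa-1,3-diene
Conditions: KOt-Bu (20 mol %), DMSO, rt
Reagents that add atoms: none
Why: Base-catalysed prototropic isomerisation brings the double bonds into conjugation, the isomer with methoxy and methyl on the two diene termini should be favoured, and residual 9 is inert in step 8.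

Step 8
Reactants: 7 methyl 4-methoxy-3,6-dioxo-5-(propan-2-yl)cyclohexa-1,4-diene-1-carboxylate; 10 1-methoxy-4-methylcyclohexa-1,3-diene
Product: 13 methyl (4aS,9bS)-8-hydroxy-6-methoxy-9b-methyl-3-oxo-7-(propan-2-yl)-1,2,3,4,4a,9b-hexahydrodibenzo[b,d]furan-9-carboxylate, via Diels–Alder adduct 11 (not isolated), via hydroquinone enone 12 (not isolated)
Conditions: Gd(OTf)3 (10 mol %), 2,6-bis(trans-4,5-diphenyl-4,5-dihydrooxazol-2-yl)pyridine (12 mol %, enantiomer chosen for the required face), 4 Å MS, CH2Cl2, −78 → −30 °C; then 1 M HCl, THF, 0 °C → rt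
Reagents that add atoms: water O
Why: Catalytic enantioselective quinone Diels–Alder reaction in which two-point binding of the ester and C14 carbonyl oxygens to the chiral gadolinium complex activates only C8=C9 and shields one face, the methyl-bearing terminus of the 1-methoxydiene bonds to the unhindered C9–H carbon and so sets C10, acid then opens the bridgehead-methoxy adduct (retro-aldol-type C3–C8 cleavage driven by aromatisation) and hydrolyses it to the enone, and the C11 phenol closes onto C5 by 5-exo-trig oxa-Michael addition on the only face it can reach, giving the cis-fused ring.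

Step 9
Reactants: 13 methyl (4aS,9bS)-8-hydroxy-6-methoxy-9b-methyl-3-oxo-7-(propan-2-yl)-1,2,3,4,4a,9b-hexahydrodibenzo[b,d]furan-9-carboxylate
Product: 14 methyl 2,4,5-trimethoxy-6-[(1R)-1-methyl-4-oxocyclohex-2-en-1-yl]-3-(propan-2-yl)benzoate
Conditions: MeI, K2CO3, DMF, 50 °C
Reagents that add atoms: iodomethane CI
Why: Williamson O-methylation coupled to E1cB retro-oxa-Michael opening (the flavanone to 2'-methoxychalcone type of ring opening), in which the phenoxide released from C5 is trapped irreversibly as its methyl ether, the temporary C5 stereocenter is erased on purpose and C10 is untouched.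

Step 10
Reactants: 14 methyl 2,4,5-trimethoxy-6-[(1R)-1-methyl-4-oxocyclohex-2-en-1-yl]-3-(propan-2-yl)benzoate
Product: 17 methyl 3-[(1R,2S)-5,7,8-trimethoxy-1-methyl-4-oxo-6-(propan-2-yl)-2-(prop-1-en-2-yl)-1,2,3,4-tetrahydronaphthalen-1-yl]propanoate, via magnesium enolate 15 (not isolated), via bridged diketone 16 (not isolated)
Conditions: CH2=C(CH3)MgBr (2.2 equiv), CuBr·SMe2 (1.1 equiv), THF, −78 → −20 °C (no silyl chloride); then DMPU, NaOMe (20 mol %), −20 → 25 °C; aq NH4Cl
Reagents that add atoms: isopropenylmagnesium bromide C=C(C)[Mg]Br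
Why: Proposed new method: the cuprate adds 1,4 to C5, the resulting C3(O)=C6 enolate 15 attacks the ortho ester carbon C7 that the axial aryl group holds over C6, loss of methoxide gives the non-enolisable bridgehead 1,3-diketone 16, and methoxide (a chain carrier, primed with NaOMe) adds to the aliphatic C3 carbonyl and expels the aryl-conjugated C6=C7 enolate of 17. The closest known reaction types are the tandem cuprate addition–Dieckmann cyclisation and the retro-Claisen cleavage of non-enolisable 1,3-diketones, and what is new is their union across a 4-(2-alkoxycarbonylaryl)cyclohexenone. Ring B closes 6-(enolexo)-exo-trig as the third bridge of a benzobicyclo[3.3.1]nonane in which C9 and C7 occupy 1,3-diaxial positions of ring T. C5 is the only new stereocenter that survives and is controlled by C10, because the cuprate attacks antiperiplanar to the pseudoaxial hexasubstituted aryl group, which places isopropenyl trans to aryl on ring T and hence cis to the C1–C3 chain on ring B (5S,10R), while the bridgehead C6 center of 16 is dictated by the bridge and vanishes on cleavage. The step needs acylation at C6 rather than C2 and cleavage at C3 rather than C7: the first is secured because the enolate is born regiospecifically and meets no proton source before closure, the second because C7 is a hindered, donor-substituted aryl ketone and only attack at C3 leads to the better stabilised enolate and an unhindered aliphatic ester.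

Step 11
Reactants: 17 methyl 3-[(1R,2S)-5,7,8-trimethoxy-1-methyl-4-oxo-6-(propan-2-yl)-2-(prop-1-en-2-yl)-1,2,3,4-tetrahydronaphthalen-1-yl]propanoate
Product: 18 methyl 3-[(1R,2S)-7-methoxy-1-methyl-4,5,8-trioxo-6-(propan-2-yl)-2-(prop-1-en-2-yl)-1,2,3,4,5,8-hexahydronaphthalen-1-yl]propanoate
Conditions: (NH4)2Ce(NO3)6, MeCN–H2O, 0 °C, short contact
Reagents that add atoms: water O
Why: Oxidative demethylation of the C11/C14 para-dimethoxy pair frees two of the three ring-C oxygens without a Lewis or Brønsted acid strong enough to protonate the isopropenyl group, and both stereocenters are remote from the reacting ring.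

Step 12
Reactants: 18 methyl 3-[(1R,2S)-7-methoxy-1-methyl-4,5,8-trioxo-6-(propan-2-yl)-2-(prop-1-en-2-yl)-1,2,3,4,5,8-hexahydronaphthalen-1-yl]propanoate
Product: 20 3-[(1R,2S)-5,7,8-trihydroxy-1-methyl-4-oxo-6-(propan-2-yl)-2-(prop-1-en-2-yl)-1,2,3,4-tetrahydronaphthalen-1-yl]propanoic acid, via hydroxyquinone acid 19 (not isolated)
Conditions: LiOH, THF–H2O (degassed), 0 °C → rt; then Na2S2O4, rt; then cold 1 M HCl to pH 3, Ar
Reagents that add atoms: lithium hydroxide [Li+].[OH-]
Why: Addition–elimination of hydroxide at the vinylogous ester carbon C12 and saponification of the methyl ester give the hydroxyquinone carboxylate, whose anionic ring should resist further base chemistry, and dithionite reduction followed by mild acidification delivers the hydrogen-bonded 11,12,14-triol without touching C5, C10 or the alkene.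

Compound list
1 | 1,2,4-trimethoxybenzene | COc1ccc(OC)c(OC)c1 | starting material
2 | 2,3,6-trimethoxyphenyllithium (not isolated) | [Li]c1c(OC)ccc(OC)c1OC | intermediate
3 | 2-(2,3,6-trimethoxyphenyl)propan-2-ol | CC(C)(O)c1c(OC)ccc(OC)c1OC | intermediate
4 | 1,2,4-trimethoxy-3-(propan-2-yl)benzene | CC(C)c1c(OC)ccc(OC)c1OC | intermediate
5 | 2,4,5-trimethoxy-3-(propan-2-yl)benzaldehyde | CC(C)c1c(OC)c(C=O)cc(OC)c1OC | intermediate
6 | methyl 2,4,5-trimethoxy-3-(propan-2-yl)benzoate | COC(=O)c1cc(OC)c(OC)c(C(C)C)c1OC | intermediate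
7 | methyl 4-methoxy-3,6-dioxo-5-(propan-2-yl)cyclohexa-1,4-diene-1-carboxylate | COC(=O)C1=CC(=O)C(OC)=C(C(C)C)C1=O | intermediate
8 | 4-methylanisole | Cc1ccc(OC)cc1 | starting material
9 | 1-methoxy-4-methylcyclohexa-1,4-diene | COC1=CCC(C)=CC1 | intermediate
10 | 1-methoxy-4-methylcyclohexa-1,3-diene | COC1=CC=C(C)CC1 | intermediate
11 | endo Diels–Alder adduct, methyl 1,6-dimethoxy-4-methyl-5,8-dioxo-7-(propan-2-yl)-1,4,4a,5,8,8a-hexahydro-1,4-ethanonaphthalene-8a-carboxylate, enedione ring syn to the etheno bridge (not isolated) | CO[C@]12CC[C@](C)(C=C1)[C@@H]3C(=O)C(OC)=C(C(C)C)C(=O)[C@]23C(=O)OC | intermediate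
12 | methyl 2,5-dihydroxy-4-methoxy-6-[(1R)-1-methyl-4-oxocyclohex-2-en-1-yl]-3-(propan-2-yl)benzoate (not isolated) | COC(=O)c1c(O)c(C(C)C)c(OC)c(O)c1[C@]1(C)CCC(=O)C=C1 | intermediate
13 | methyl (4aS,9bS)-8-hydroxy-6-methoxy-9b-methyl-3-oxo-7-(propan-2-yl)-1,2,3,4,4a,9b-hexahydrodibenzo[b,d]furan-9-carboxylate, cis-fused | COC(=O)c1c(O)c(C(C)C)c(OC)c2O[C@H]3CC(=O)CC[C@@]3(C)c12 | intermediate
14 | methyl 2,4,5-trimethoxy-6-[(1R)-1-methyl-4-oxocyclohex-2-en-1-yl]-3-(propan-2-yl)benzoate | COC(=O)c1c(OC)c(C(C)C)c(OC)c(OC)c1[C@]1(C)CCC(=O)C=C1 | intermediate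
15 | bromomagnesium C3=C6 enolate of the (3S,4R)-4-aryl-4-methyl-3-(prop-1-en-2-yl)cyclohexanone, isopropenyl trans to aryl (not isolated) | C=C(C)[C@@H]1C=C(O[Mg]Br)CC[C@@]1(C)c1c(OC)c(OC)c(C(C)C)c(OC)c1C(=O)OC | intermediate
16 | benzobicyclo[3.3.1]nonanedione with C3 and C7 ketones flanking bridgehead C6, isopropenyl on the one-carbon bridge C5 pointing away from the benzo bridge (not isolated) | C=C(C)[C@@H]1[C@H]2C(=O)c3c(OC)c(C(C)C)c(OC)c(OC)c3[C@]1(C)CCC2=O | intermediate
17 | methyl 3-[(1R,2S)-5,7,8-trimethoxy-1-methyl-4-oxo-6-(propan-2-yl)-2-(prop-1-en-2-yl)-1,2,3,4-tetrahydronaphthalen-1-yl]propanoate | C=C(C)[C@@H]1CC(=O)c2c(OC)c(C(C)C)c(OC)c(OC)c2[C@]1(C)CCC(=O)OC | intermediate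
18 | methyl 3-[(1R,2S)-7-methoxy-1-methyl-4,5,8-trioxo-6-(propan-2-yl)-2-(prop-1-en-2-yl)-1,2,3,4,5,8-hexahydronaphthalen-1-yl]propanoate | C=C(C)[C@@H]1CC(=O)C2=C(C(=O)C(OC)=C(C(C)C)C2=O)[C@]1(C)CCC(=O)OC | intermediate
19 | 3-[(1R,2S)-7-hydroxy-1-methyl-4,5,8-trioxo-6-(propan-2-yl)-2-(prop-1-en-2-yl)-1,2,3,4,5,8-hexahydronaphthalen-1-yl]propanoic acid (not isolated) | C=C(C)[C@@H]1CC(=O)C2=C(C(=O)C(O)=C(C(C)C)C2=O)[C@]1(C)CCC(=O)O | intermediate
20 | 3-[(1R,2S)-5,7,8-trihydroxy-1-methyl-4-oxo-6-(propan-2-yl)-2-(prop-1-en-2-yl)-1,2,3,4-tetrahydronaphthalen-1-yl]propanoic acid | C=C(C)[C@@H]1CC(=O)c2c(O)c(C(C)C)c(O)c(O)c2[C@]1(C)CCC(=O)O | target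

Total step count: 12. Longest linear sequence: 10 steps (steps 1–5 and 8–12, from 1,2,4-trimethoxybenzene).

Steps most likely to fail

Step 10. The conjugate addition next to the quaternary carbon may be slow. The enolate may persist without closing onto the twisted, hindered benzoate. Proton exchange before closure may let C2 compete with C6. The fallback uses known chemistry and replaces the Claisen closure by an aldol closure at the aldehyde oxidation level. It sets out from 14. LiAlH4 (THF, 0 °C) reduces ester and enone to the allylic/benzylic diol F1. Dess–Martin periodinane re-oxidises both carbinols to the enone aldehyde F2. The same cuprate then triggers a tandem conjugate addition–intramolecular aldol reaction that forms the same C6–C7 bond and gives the bridged ketol F3. Dess–Martin oxidation gives 16, now isolated, and NaOMe in MeOH cleaves it by retro-Claisen to 17, where the route is rejoined.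

Step 8. Hydride or electron transfer from the electron-rich diene to the quinone may aromatise the diene. Facial selectivity may erode if the bond formation runs through an open Michael-type pathway. The fallback moves the source of asymmetry from the cycloaddition to a desymmetrisation. It sets out from 7 and 10. Achiral catalysis with Sc(OTf)3 followed by the same acid treatment gives the racemic cis-fused ketone F4. Methylation as in step 9 gives the racemic enone F5. Hydrogenation (H2, Pd/C, EtOAc) gives the achiral 4-aryl-4-methylcyclohexanone F6. Enantiotopic deprotonation with chiral lithium bis(1-phenylethyl)amide and Me3SiCl at −78 °C (base enantiomer chosen for the R series) gives the silyl enol ether F7. Saegusa–Ito oxidation with Pd(OAc)2 in MeCN then comes back to the route at 14.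

Step 12. Enolisation at C6 of the acylquinone in base may be followed by internal redox tautomerisation, with loss of the C5 configuration. The triol may also re-oxidise in air during isolation. The fallback avoids base at the quinone stage. It sets out from 18. Na2S2O4 (THF–H2O) reduces the quinone first to the 12-O-methyl hydroquinone ester F8. AlI3 with pyridine in MeCN cleaves the methyl ether next to the free C11 phenol by neighbouring-group assistance, with pyridine scavenging acid so that the alkene is spared, and gives the triol methyl ester F9. LiOH in degassed THF–H2O followed by mild acidification comes back to the route at 20.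

Further compounds
F1 | step 10 | (4R)-4-[2-(hydroxymethyl)-3,5,6-trimethoxy-4-(propan-2-yl)phenyl]-4-methylcyclohex-2-en-1-ol, carbinol epimers | OCc1c(OC)c(C(C)C)c(OC)c(OC)c1[C@]1(C)CCC(O)C=C1
F2 | step 10 | 2,4,5-trimethoxy-6-[(1R)-1-methyl-4-oxocyclohex-2-en-1-yl]-3-(propan-2-yl)benzaldehyde | O=Cc1c(OC)c(C(C)C)c(OC)c(OC)c1[C@]1(C)CCC(=O)C=C1
F3 | step 10 | bridged ketol, the C7 carbinol analogue of 16, carbinol configuration open | C=C(C)[C@@H]1[C@H]2C(O)c3c(OC)c(C(C)C)c(OC)c(OC)c3[C@]1(C)CCC2=O
F4 | step 8 | racemic cis-fused form of 13 | COC(=O)c1c(O)c(C(C)C)c(OC)c2OC3CC(=O)CCC3(C)c12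
F5 | step 8 | racemic form of 14 | COC(=O)c1c(OC)c(C(C)C)c(OC)c(OC)c1C1(C)CCC(=O)C=C1
F6 | step 8 | methyl 2,4,5-trimethoxy-6-(1-methyl-4-oxocyclohexyl)-3-(propan-2-yl)benzoate, achiral | COC(=O)c1c(OC)c(C(C)C)c(OC)c(OC)c1C1(C)CCC(=O)CC1
F7 | step 8 | methyl 2,4,5-trimethoxy-6-[(1R)-1-methyl-4-(trimethylsilyloxy)cyclohex-3-en-1-yl]-3-(propan-2-yl)benzoate | COC(=O)c1c(OC)c(C(C)C)c(OC)c(OC)c1[C@]1(C)CCC(O[Si](C)(C)C)=CC1
F8 | step 12 | methyl 3-[(1R,2S)-5,8-dihydroxy-7-methoxy-1-methyl-4-oxo-6-(propan-2-yl)-2-(prop-1-en-2-yl)-1,2,3,4-tetrahydronaphthalen-1-yl]propanoate | C=C(C)[C@@H]1CC(=O)c2c(O)c(C(C)C)c(OC)c(O)c2[C@]1(C)CCC(=O)OC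
F9 | step 12 | methyl 3-[(1R,2S)-5,7,8-trihydroxy-1-methyl-4-oxo-6-(propan-2-yl)-2-(prop-1-en-2-yl)-1,2,3,4-tetrahydronaphthalen-1-yl]propanoate | C=C(C)[C@@H]1CC(=O)c2c(O)c(C(C)C)c(O)c(O)c2[C@]1(C)CCC(=O)OC
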